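(The data come from a simulation for an exercise, and the scatter is random.)

Count amounts first: the share asked for, the selectivity, is target over target plus trapped intermediate, so find those two amounts in percent of the starting material charged.

| flask | starting material | capture agent | temperature | remark | time |
|---|---|---|---|---|---|
| autumn | 0.90 M | 0.074 M | 42 °C | run made earlier |  |
| winter | 0.90 M | 1 M | 59 °C | run made earlier |  |
| dusk | 1 M | 0.27 M | 42 °C | run made earlier |  |
| green | 0.60 M | 0.800 M | 65 °C |  | 20 d |
| grey | 1.5 M | 0.270 M | 35 °C |  | 20 d |
| ochre | 0.30 M | 0.0600 M | 50 °C |  | 20 d |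
| violet | 0.90 M | 0.270 M | 50 °C |  | 20 d |
| amber | 0.90 M | 0.0600 M | 35 °C |  | 20 d |
| red | 2.5 M | 0.500 M | 50 °C |  | 20 d |

| run | time / d | target / % | trapped intermediate / % | starting material / % |
|---|---|---|---|---|
| autumn | 4.00 | 7 | 6 | 0 |
| autumn | 8.00 | 6 | 6 | 1 |
| autumn | 10.0 | 9 | 1 | 3 |
| autumn | 15.0 | 5 | 6 | 2 |
| winter | 0.625 | 7 | 17 | 0 |
| winter | 1.67 | 5 | 29 | 0 |
| winter | 4.00 | 4 | 49 | 0 |
| winter | 10.0 | 8 | 70 | 0 |
| dusk | 4.00 | 7 | 9 | 1 |
| dusk | 8.00 | 4 | 15 | 0 |
| dusk | 10.0 | 7 | 15 | 0 |
| dusk | 15.0 | 7 | 16 | 2 |

(standard deviation of a reading: 2 percentage points)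

- the flasks by share of target in all that became target or trapped intermediate, highest first, at 20 d (green / grey / ochre / violet / amber / red)
- the share of target in all that became target or trapped intermediate of the flask you put first, at 20 d
- the share of target in all that became target or trapped intermediate of the flask you put last, at 20 d

- steps thought possible: intermediate A -> intermediate C; capture agent + intermediate B -> trapped intermediate; intermediate B <-> intermediate C; starting material <-> intermediate A; starting material -> intermediate B; starting material -> target

Where does target stop? Average its column over the earlier runs to get 6.33%. Winter shows no clear rise, reading 7% at 0.625 d and 8% at 10.0 d, so assume this amount for the new flasks.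

How much can be trapped? One capture agent makes one trapped intermediate, so the ceiling is c(capture agent)/c(starting material), unless that passes the charge. Amber has the lowest ceiling, 6.67%, which gives 48.7%, its full-capture share: target over target plus a filled ceiling. Green has the highest ceiling, 133%, which passes the charge, so its full-capture share is the target amount itself, 6.33%.

How far up does each flask climb by 20 d? Dusk had filled 59.3% of its ceiling at 15.0 d, as a reading. Amber is colder, so expect it short of its ceiling and above 48.7%. Green is hotter than winter, which read 70% trapped at 10.0 d, so expect it near 6.33%. My reckoning therefore puts amber first and green last.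

The forecast, holding that target comes “only from the early direct branch”, gives amber > ochre > grey > red > violet > green, with 54% (44% to 64%) for amber and 7% (5.5% to 10%) for green.

The flasks give amber > ochre > grey > red > violet > green, with 58.4% for amber and 7.81% for green.

    intermediate A → intermediate C (k = 0.0800 /h, Ea = 109 kJ/mol)
    capture agent + intermediate B → trapped intermediate (k = 0.0150 /M/h, Ea = 68.0 kJ/mol)
    intermediate B ⇌ intermediate C (K = 2.40, k = 0.0240 /h, Ea = 109 kJ/mol, ΔH = −22.0 kJ/mol)
    starting material ⇌ intermediate A (K = 2.40, k = 0.0640 /h, Ea = 111 kJ/mol, ΔH = 3.00 kJ/mol)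
    starting material → intermediate B (k = 0.220 /h, Ea = 101 kJ/mol)
    starting material → target (k = 0.0180 /h, Ea = 114 kJ/mol)
    (constants at 50 °C)

In amber, capture alone, with capture agent as charged, would halve intermediate B in 110 d, longer than the 20 d asked. At 0.670 d, amber's intermediate B goes to intermediate C 13 times faster, forward step alone, than to capture. At 20.0 d amber keeps 44.7% of its own capture agent and stands at 58.4%, above its full-capture share of 48.7%. At 200 d it keeps 1.56% and stands at 44.2%. Red, with a full-capture share of 24.1%, keeps 1.21% of its own capture agent at 20.0 d and stands at 24.2%.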